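Over 80 min of isothermal stirring, amber, blue, teal and grey differ in initiator loading, and the earlier runs alder, oak and maple show what loading does.

| flask | substrate | reagent | initiator | remark | time |
|---|---|---|---|---|---|
| alder | 0.10 M | 5 equiv | 1.1 mol% | run made earlier |  |
| oak | 0.10 M | 5 equiv | 5.2 mol% | run made earlier |  |
| maple | 0.10 M | 5 equiv | 20 mol% | run made earlier |  |
| amber | 0.10 M | 5.00 equiv | 1 mol% |  | 80 min |
| blue | 0.10 M | 5.00 equiv | 3 mol% |  | 80 min |
| teal | 0.10 M | 5.00 equiv | 8 mol% |  | 80 min |
| grey | 0.10 M | 5.00 equiv | 25 mol% |  | 80 min |

| alder: time / min | alder: target / % | oak: time / min | oak: target / % | maple: time / min | maple: target / % |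
|---|---|---|---|---|---|
| 4.00 | 3.9 | 8.00 | 15.7 | 8.00 | 30.2 |
| 10.0 | 8.7 | 15.0 | 28.4 | 15.0 | 54.7 |
| 20.0 | 17.4 | 25.0 | 46.8 | 25.0 | 86.4 |
| 30.0 | 26.2 | 30.0 | 54.8 | 30.0 | 96.4 |
| 40.0 | 33.8 | 40.0 | 70.7 | 40.0 | 94.9 |

(standard deviation of a reading: 0.3 percentage points)

- "hardly changes" means that all values lie within two and a half points (for a concentration: within two and a half percent of the largest)

- amount of target at the end, in percent of the substrate charged for amber, blue, teal, grey, in this order
- how that number moves from the first to the last of them (hardly changes / rises, then falls / falls, then rises / rises all the way / falls all the way)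

In alder, target climbs almost straight, 17.4% at 20.0 min and 33.8% at 40.0 min, so a reading divided by its time serves as a rate. At 30.0 min, the common logarithm of the oak-to-alder target ratio, divided by that of their loading ratio, gives 0.475, the apparent order in initiator.

My own reckoning scales alder's straight rate by this power to obtain a clearance time, in which target would reach the full charge at constant rate. Amber's is 124 min, longer than 80 min, so amber's target should stand near 64.6% at that time. Blue's is 73.5 min, shorter than 80 min, so blue should finish. Past clearance, maple reads 96.4% at 30.0 min but 94.9% at 40.0 min, so the row should rise, then fall.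

The forecast, reading “half order in initiator, as for a radical chain”, gives 55%, 94%, 94% and 89%, with the shape rises, then falls. Its amber stands lower than mine.

The flasks give 60.6%, 92.2%, 90.0% and 88.6%, with the shape rises, then falls.

    initiator → 2 initiating radical (k = 7.10 × 10⁻⁵ min⁻¹)
    substrate + initiating radical → capped initiator + first chain carrier (k = 1.90 × 10⁵ L mol⁻¹ s⁻¹)
    reagent + first chain carrier → target + second chain carrier (k = 3.60 × 10⁵ L mol⁻¹ min⁻¹)
    substrate + second chain carrier → by-product + first chain carrier (k = 35000 L mol⁻¹ s⁻¹)
    2 first chain carrier → ended chains (k = 5.00 × 10⁷ L mol⁻¹ s⁻¹)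
    target ⇌ isomer of the product (K = 0.600, k = 0.00200 min⁻¹)

Amber's 60.6% lies below the reckoned 64.6%. With the step from target to isomer of the product switched off, amber's target ends at 65.2%. On blue, the order 0.475 gives a clearance time of 73.5 min, and blue's substrate falls under 2.00% of its charge at 72.3 min.

The numbers in the tables are calculated for substances that don't exist; scatter was added.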